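**Retrosynthetic overview**

1. The target is (S)-2-heptadecyl-5,7-dihydroxy-6,8-dimethylchroman-4-one; its two phenols are unmasked last from the 5,7-dimethyl ether.
2. Ring B (O1, C2, C3, C4, C4a, C8a) is opened at C3–C2 and O1–C8a, giving octadecanal (C2 and O1) and the enol silane of a fully substituted 2-fluoroaryl methyl ketone. Forward, an enantioselective Mukaiyama aldol reaction makes C3–C2 and sets C2, and the aldol oxygen then displaces fluoride at C8a in the same flask.
3. Enabling feature: O1–C8a=C4a–C4=O is a vinylogous ester, so C8a (ortho to the C4 carbonyl) accepts an oxygen nucleophile by SNAr, while C3 is the only enolisable carbon of the same ketone. C3–C4–C4a–C8a therefore acts towards the aldehyde C=O like a 1-alkoxy-3-silyloxydiene built into ring A, and the expelled fluoride desilylates the next aldol.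
4. Ring A is bought as 1-fluoro-3,5-dimethoxybenzene and filled by acylation, dibromination and double methylation; the fluorine is an activating group that leaves in the key step.
5. Order of ring formation: ring A is present from the start, ring B is closed in step 5.

Key step: step 5

Assumption: the (S)-tryptophan-derived oxazaborolidinone is taken to bind the aldehyde with its Si face covered by the indole, so that the Re face is attacked; should the aldol stage give the (R) series, the catalyst from (R)-tryptophan is used and nothing else changes.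

**Route**

Step 1
Reactants: 1 1-fluoro-3,5-dimethoxybenzene
Product: 2 1-(2-fluoro-4,6-dimethoxyphenyl)ethan-1-one
Conditions: AcCl (1.1 equiv), AlCl3 (1.2 equiv), CH2Cl2, −10 to 0 °C; chromatography to remove the minor regioisomer
Reagents that add atoms: acetyl chloride, CC(=O)Cl
Why: Friedel–Crafts acylation should prefer the carbon between F and one methoxy group, which is para to the other methoxy group and less hindered than the carbon between the two methoxy groups; the low temperature keeps AlCl3 from cleaving the ortho methyl ether.

Step 2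
Reactants: 2 1-(2-fluoro-4,6-dimethoxyphenyl)ethan-1-one
Product: 3 1-(3,5-dibromo-2-fluoro-4,6-dimethoxyphenyl)ethan-1-one
Conditions: NBS (2.1 equiv), MeCN, 0 °C to rt
Reagents that add atoms: N-bromosuccinimide, O=C1CCC(=O)N1Br
Why: Electrophilic aromatic bromination; the only two ring C–H positions left are each ortho or para to both methoxy groups and meta to the acetyl group, so both are brominated and no regiochemical question arises.

Step 3
Reactants: 3 1-(3,5-dibromo-2-fluoro-4,6-dimethoxyphenyl)ethan-1-one
Product: 4 1-(2-fluoro-4,6-dimethoxy-3,5-dimethylphenyl)ethan-1-one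
Conditions: MeZnCl (3 equiv), Pd(P(t-Bu)3)2 (5 mol%), THF, 60 °C
Reagents that add atoms: methylzinc chloride, C[Zn]Cl
Why: Double Negishi coupling; zerovalent palladium with a bulky electron-rich phosphine inserts into both di-ortho-substituted C–Br bonds, and the organozinc reagent is too weakly basic and nucleophilic to touch the methyl ketone or the C–F bond.

Step 4
Reactants: 4 1-(2-fluoro-4,6-dimethoxy-3,5-dimethylphenyl)ethan-1-one
Product: 5 {[1-(2-fluoro-4,6-dimethoxy-3,5-dimethylphenyl)ethenyl]oxy}trimethylsilane
Conditions: TMSOTf (1.3 equiv), Et3N (1.6 equiv), CH2Cl2, 0 °C; pentane extraction, used without chromatography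
Reagents that add atoms: trimethylsilyl trifluoromethanesulfonate, C[Si](C)(C)OS(=O)(=O)C(F)(F)F
Why: Soft enolisation and O-silylation of a methyl ketone with a single enolisable position, so only one enol silane can form.

Step 5
Reactants: 5 {[1-(2-fluoro-4,6-dimethoxy-3,5-dimethylphenyl)ethenyl]oxy}trimethylsilane, 6 octadecanal
Product: 8 (S)-2-heptadecyl-5,7-dimethoxy-6,8-dimethylchroman-4-one, via silyl aldol ether 7 (not isolated)
Conditions: (S)-2-butyl-4-(1H-indol-3-ylmethyl)-3-(4-methylphenylsulfonyl)-1,3,2-oxazaborolidin-5-one (20 mol%, from N-tosyl-(S)-tryptophan and BuB(OH)2), EtCN–CH2Cl2, −78 °C, slow addition of 6 (1.3 equiv); then Bu4N[Ph3SiF2] (0.5 equiv), THF, −78 °C to rt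
Reagents that add atoms: none
Why: The oxazaborolidinone activates 6 at boron and 5 adds through an open transition state (Mukaiyama aldol reaction), silyl transfer to the aldolate giving silyl ether 7. Fluoride then cleaves the O–Si bond and the alkoxide adds to C8a, ortho to the ketone, and expels fluoride (SNAr by addition–elimination); that fluoride desilylates the next molecule of 7, so the closure is a chain process with Me3SiF as the only by-product and the mixture never turns strongly basic. The closest known reaction types are the oxazaborolidinone-catalysed Mukaiyama aldol reaction of aryl methyl ketone enol silanes with aliphatic aldehydes, its extension to 1-methoxy-3-silyloxybutadienes with ring closure to dihydropyranones, the fluoride-catalysed SNAr etherification of activated aryl fluorides with silyl ethers, and the base-mediated closure of 3-hydroxy-1-(2-fluoroaryl) ketones to chroman-4-ones. Ring B closes as a six-membered ring by attack of O1 on the sp2 carbon C8a of the C8a=C4a–C4=O unit (6-endo-trig conjugate addition to an anionic σ-adduct that is an enolate of the C4 ketone, then loss of fluoride). C2 is the only stereocentre and is set in the C–C bond formation by the catalyst alone (both partners are achiral; attack on the Re face of 6 gives the S configuration), and the ring closure cannot change it because the C2–O1 bond is never broken. The step needs enantioface selectivity (catalyst), a single enolate position (the ketone has only one methyl group), substitution at C8a and not at the methoxy-bearing ortho carbon (fluoride is by far the better nucleofuge and activates its own carbon), and ring closure faster than retro-aldol cleavage or β-elimination (favoured by the activated C–F bond and the low standing concentration of alkoxide).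

Step 6
Reactants: 8 (S)-2-heptadecyl-5,7-dimethoxy-6,8-dimethylchroman-4-one
Product: 9 (S)-2-heptadecyl-5,7-dihydroxy-6,8-dimethylchroman-4-one
Conditions: BBr3 (5 equiv), CH2Cl2, −78 to 0 °C; then ice-water
Reagents that add atoms: none
Why: Lewis-acid cleavage of aryl methyl ethers; BBr3 should remove the C5 methyl group through the chelate with the C4 carbonyl and the C7 methyl group, whose oxygen is twisted out of conjugation by two ortho methyl groups, whereas O1 is a vinylogous ester oxygen and a poor donor, so the O1–C2 bond and the C2 stereocentre should stay untouched.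

**Compound list**

1 | 1-fluoro-3,5-dimethoxybenzene | COc1cc(F)cc(OC)c1 | starting material
2 | 1-(2-fluoro-4,6-dimethoxyphenyl)ethan-1-one | CC(=O)c1c(F)cc(OC)cc1OC | intermediate
3 | 1-(3,5-dibromo-2-fluoro-4,6-dimethoxyphenyl)ethan-1-one | CC(=O)c1c(F)c(Br)c(OC)c(Br)c1OC | intermediate
4 | 1-(2-fluoro-4,6-dimethoxy-3,5-dimethylphenyl)ethan-1-one | CC(=O)c1c(F)c(C)c(OC)c(C)c1OC | intermediate
5 | {[1-(2-fluoro-4,6-dimethoxy-3,5-dimethylphenyl)ethenyl]oxy}trimethylsilane | C=C(O[Si](C)(C)C)c1c(F)c(C)c(OC)c(C)c1OC | intermediate
6 | octadecanal | CCCCCCCCCCCCCCCCCC=O | starting material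
7 | (S)-1-(2-fluoro-4,6-dimethoxy-3,5-dimethylphenyl)-3-(trimethylsilyloxy)icosan-1-one (not isolated) | CCCCCCCCCCCCCCCCC[C@H](O[Si](C)(C)C)CC(=O)c1c(F)c(C)c(OC)c(C)c1OC | intermediate
8 | (S)-2-heptadecyl-5,7-dimethoxy-6,8-dimethylchroman-4-one | CCCCCCCCCCCCCCCCC[C@H]1CC(=O)c2c(OC)c(C)c(OC)c(C)c2O1 | intermediate
9 | (S)-2-heptadecyl-5,7-dihydroxy-6,8-dimethylchroman-4-one | CCCCCCCCCCCCCCCCC[C@H]1CC(=O)c2c(O)c(C)c(O)c(C)c2O1 | target

**Step count**

Total: 6 steps. Longest linear sequence: 6 steps (1 to 9); octadecanal enters in step 5.

**Steps most likely to fail**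

Step 5. The waxy long-chain aldehyde may crystallise at −78 °C, so that an uncatalysed or silyl-cation-catalysed aldol pathway erodes the enantioface selectivity. In the fluoride stage, retro-aldol cleavage or β-elimination of the alkoxide may outrun ring closure. The fallback sets out from 4 and forms the C2–alkyl bond instead of the C3–C2 bond. Formylation of 4 (NaH, HCO2Et, THF) gives 3-(2-fluoro-4,6-dimethoxy-3,5-dimethylphenyl)-3-oxopropanal F1 as its sodium enolate. On warming, the enolate oxygen displaces fluoride and closes 5,7-dimethoxy-6,8-dimethyl-4H-chromen-4-one F2. Copper-catalysed enantioselective conjugate addition of heptadecylmagnesium bromide (CuBr·SMe2, a ferrocenyl diphosphine of the Josiphos family in the antipode that gives the (S)-product, t-BuOMe, −78 °C) then sets C2, and the route is rejoined at 8.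

Step 6. A boron enolate of the chromanone may eliminate the O1 aryloxide, opening ring B; reclosure would erode the optical purity. Cleavage of the C7 ether may also stop short. The fallback sets out from 4 and moves the demethylation ahead of the stereocentre. BBr3 converts 4 into 1-(2-fluoro-4,6-dihydroxy-3,5-dimethylphenyl)ethan-1-one F3. Benzylation (BnBr, K2CO3, DMF, 60 °C) gives 1-[4,6-bis(benzyloxy)-2-fluoro-3,5-dimethylphenyl]ethan-1-one F4. TMSOTf/Et3N gives {[1-(4,6-bis(benzyloxy)-2-fluoro-3,5-dimethylphenyl)ethenyl]oxy}trimethylsilane F5. The conditions of step 5 with 6 give, by way of (S)-1-[4,6-bis(benzyloxy)-2-fluoro-3,5-dimethylphenyl]-3-(trimethylsilyloxy)icosan-1-one F6, the chromanone (S)-5,7-bis(benzyloxy)-2-heptadecyl-6,8-dimethylchroman-4-one F7. Neutral hydrogenolysis (H2, Pd/C, EtOAc) then rejoins the route at 9.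

Step 3. Oxidative addition at the bromide between the two methoxy groups may be slow, so that the second coupling stalls or protodebromination takes over. The fallback sets out from 2 and brings in both methyl carbons as electrophiles. Blanc chloromethylation (paraformaldehyde, HCl, ZnCl2, AcOH) gives 1-[3,5-bis(chloromethyl)-2-fluoro-4,6-dimethoxyphenyl]ethan-1-one F8. Hydrogenolysis of the two benzylic C–Cl bonds (H2, Pd/C, Et3N, EtOAc) rejoins the route at 4.

**Further compounds**

F1 | step 5 | 3-(2-fluoro-4,6-dimethoxy-3,5-dimethylphenyl)-3-oxopropanal (sodium enolate in the flask, not isolated) | O=CCC(=O)c1c(F)c(C)c(OC)c(C)c1OC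
F2 | step 5 | 5,7-dimethoxy-6,8-dimethyl-4H-chromen-4-one | O=C1C=COc2c(C)c(OC)c(C)c(OC)c12
F3 | step 6 | 1-(2-fluoro-4,6-dihydroxy-3,5-dimethylphenyl)ethan-1-one | CC(=O)c1c(F)c(C)c(O)c(C)c1O
F4 | step 6 | 1-[4,6-bis(benzyloxy)-2-fluoro-3,5-dimethylphenyl]ethan-1-one | CC(=O)c1c(F)c(C)c(OCc2ccccc2)c(C)c1OCc1ccccc1
F5 | step 6 | {[1-(4,6-bis(benzyloxy)-2-fluoro-3,5-dimethylphenyl)ethenyl]oxy}trimethylsilane | C=C(O[Si](C)(C)C)c1c(F)c(C)c(OCc2ccccc2)c(C)c1OCc1ccccc1
F6 | step 6 | (S)-1-[4,6-bis(benzyloxy)-2-fluoro-3,5-dimethylphenyl]-3-(trimethylsilyloxy)icosan-1-one (not isolated) | CCCCCCCCCCCCCCCCC[C@H](O[Si](C)(C)C)CC(=O)c1c(F)c(C)c(OCc2ccccc2)c(C)c1OCc1ccccc1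
F7 | step 6 | (S)-5,7-bis(benzyloxy)-2-heptadecyl-6,8-dimethylchroman-4-one | CCCCCCCCCCCCCCCCC[C@H]1CC(=O)c2c(OCc3ccccc3)c(C)c(OCc3ccccc3)c(C)c2O1
F8 | step 3 | 1-[3,5-bis(chloromethyl)-2-fluoro-4,6-dimethoxyphenyl]ethan-1-one | CC(=O)c1c(F)c(CCl)c(OC)c(CCl)c1OC
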